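**Retrosynthetic overview**

- The target 14 comes from the bis(O-methyl oxime) tetrapivalate 11 by reductive removal of the two oxime ethers and methanolysis of the four aryl esters. TiCl3 is used for the oxime cleavage because methoximes of di-ortho-substituted aryl ketones resist plain hydrolysis.
- 11 comes from 9 by converting C6'–H into C6'–OCH3 on both rings. The feature this rests on: on each ring (C1' acyl, C2' OH, C3' CH2 bridge, C4' OH, C5' CH3, C6' OCH3), C6' is the one carbon that no phenol can activate, being meta to both the C2' and C4' oxygens. It is, however, ortho to the C1' ketone, so an N-donor made from that ketone can deliver palladium to it.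
- 9 comes from the dimer 6 by oximation and pivaloylation. 6 comes from ketone 3 and formaldehyde, joined at C3', the only free carbon ortho/para to both hydroxyls. 3 comes from 4-methylresorcinol and isovaleryl chloride.
- No ring is formed. Both benzene rings are bought as 4-methylresorcinol. Bond order: C1'–acyl, then C3'–CH2–C3', then the two C6'–O bonds.

Key step: step 5

Remark: primed locants follow the target name. The oxime ethers are taken as E (O-methyl anti to the aryl group), the geometry set by hydrogen bonding in step 3. Their geometry after step 5 is immaterial because they are removed.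

**Route**

Step 1
Reactants: 1 4-methylresorcinol; 2 isovaleryl chloride
Product: 3 1-(2,4-dihydroxy-5-methylphenyl)-3-methylbutan-1-one
Conditions: AlCl3 (3.5 equiv), PhNO2/CH2Cl2, 0 °C to 50 °C; aq. HCl work-up
Reagents that add atoms: isovaleryl chloride (2), CC(C)CC(Cl)=O
Why: Friedel–Crafts acylation (any aryl ester formed first converges by Fries rearrangement under the same AlCl3 conditions) should go to C6 of the resorcinol, the unhindered carbon ortho to one hydroxyl and para to the other, and the chelated ortho-hydroxy ketone formed is deactivated against a second acylation.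

Step 2
Reactants: 3 1-(2,4-dihydroxy-5-methylphenyl)-3-methylbutan-1-one (2 equiv); 4 formaldehyde
Product: 6 bis[2,6-dihydroxy-3-methyl-5-(3-methylbutanoyl)phenyl]methane, via 3'-hydroxymethyl ketone 5 (not isolated)
Conditions: 37% aq. HCHO (0.5 equiv), NaOH, H2O/MeOH, rt to 50 °C; then aq. HCl
Reagents that add atoms: formaldehyde (4), C=O
Why: Lederer–Manasse hydroxymethylation of the phenoxide should occur at C3', the only free ring carbon ortho or para to the two oxygens (C5' carries the methyl group, C6' is meta to both), and the hydroxymethyl phenol 5 then loses hydroxide to an ortho-quinone methide that a second phenoxide of 3 captures at its own C3' by conjugate addition, as in the formaldehyde dimerisation of acylphloroglucinols.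

Step 3
Reactants: 6 bis[2,6-dihydroxy-3-methyl-5-(3-methylbutanoyl)phenyl]methane; 7 O-methylhydroxylamine hydrochloride
Product: 8 bis{2,6-dihydroxy-3-[(1E)-N-methoxy-3-methylbutanimidoyl]-5-methylphenyl}methane
Conditions: MeONH2·HCl (4 equiv), NaOAc, EtOH, reflux
Reagents that add atoms: O-methylhydroxylamine hydrochloride (7), CON.Cl
Why: Oxime ether condensation at both ketones under thermodynamic control should give the E,E isomer, because the C2' hydroxyl hydrogen-bonds to the oxime nitrogen, which turns the nitrogen lone pair toward the ring and the O-methyl group away from it.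

Step 4
Reactants: 8 bis{2,6-dihydroxy-3-[(1E)-N-methoxy-3-methylbutanimidoyl]-5-methylphenyl}methane
Product: 9 bis{3-[(1E)-N-methoxy-3-methylbutanimidoyl]-5-methyl-2,6-bis(pivaloyloxy)phenyl}methane
Conditions: PivCl (6 equiv), Et3N, DMAP (0.4 equiv), CH2Cl2, rt to reflux
Reagents that add atoms: pivaloyl chloride, CC(C)(C)C(Cl)=O
Why: DMAP-catalysed O-acylation through the N-pivaloylpyridinium ion should esterify all four phenols, while the oxime ethers offer no acylable site and keep their E geometry at these temperatures.

Step 5
Reactants: 9 bis{3-[(1E)-N-methoxy-3-methylbutanimidoyl]-5-methyl-2,6-bis(pivaloyloxy)phenyl}methane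
Product: 11 bis{4-methoxy-3-[(1E)-N-methoxy-3-methylbutanimidoyl]-5-methyl-2,6-bis(pivaloyloxy)phenyl}methane, via mono-C6'-methoxy bis(oxime ether) 10 (not isolated)
Conditions: Pd(OAc)2 (10 mol%), PhI(OAc)2 (3 equiv, two portions), MeOH, 90 °C, sealed tube
Reagents that add atoms: methanol, CO
Why: Each E oxime nitrogen should bind divalent palladium, and acetate-assisted concerted metalation–deprotonation of the adjacent C6'–H gives a five-membered N,C-palladacycle; PhI(OAc)2 oxidises it to a tetravalent palladium aryl, which takes a methoxide ligand from the solvent and forms the aryl–OCH3 bond by C–O reductive elimination, returning divalent palladium. The closest known reaction type is the Pd(OAc)2/PhI(OAc)2 ortho C–H oxygenation of aryl ketone O-methyl oximes, which gives aryl acetates in acetic acid and aryl methyl ethers in methanol; here it runs twice on one molecule, through 10. No ring is closed and no stereocentre is formed. Site selectivity is secured because C6'–H is the only aryl C–H on each ring and the geometry fixed in step 3 points the nitrogen at it, while on the other side of the C=N bond the isobutyl chain has no C–H placed for a five-membered palladacycle. Chemoselectivity is needed in two respects: methoxide must transfer in preference to acetate, which the large excess of methanol favours, and the rings must not be oxidised by the hypervalent iodine reagent, which the four pivalates prevent by keeping every phenol masked as a bulky ester that resists methanolysis. Because the oxygen arrives already methylated, no later step has to distinguish one phenol from the others.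

Step 6
Reactants: 11 bis{4-methoxy-3-[(1E)-N-methoxy-3-methylbutanimidoyl]-5-methyl-2,6-bis(pivaloyloxy)phenyl}methane
Product: 13 bis[4-methoxy-3-methyl-5-(3-methylbutanoyl)-2,6-bis(pivaloyloxy)phenyl]methane, via bis(N–H ketimine) tetrapivalate 12 (not isolated)
Conditions: TiCl3 (aq. HCl solution, 8 equiv), dioxane/H2O, 60 °C
Reagents that add atoms: water, O
Why: Reductive deoximation should work because trivalent titanium cleaves each N–O bond by two one-electron transfers to give the N–H ketimine 12, which the aqueous acid hydrolyses to the ketone as in the second stage of a Hoesch synthesis, and the aryl pivalates tolerate the dilute acid (any pivalate lost here is removed in step 7 anyway).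

Step 7
Reactants: 13 bis[4-methoxy-3-methyl-5-(3-methylbutanoyl)-2,6-bis(pivaloyloxy)phenyl]methane
Product: 14 3',3'''-methylenebis(2',4'-dihydroxy-6'-methoxy-β,5'-dimethylbutyrophenone)
Conditions: NaOMe (6 equiv), MeOH/THF, rt, argon; then aq. HCl
Reagents that add atoms: none
Why: Zemplén-type transesterification should cleave all four aryl pivalates to methyl pivalate at room temperature, since phenoxide is a good leaving group, without touching the aryl methyl ethers, the ketones or the methylene bridge, and acidification returns the tetraphenol.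

**Compound list**

1 | 4-methylresorcinol (4-methylbenzene-1,3-diol) | Cc1ccc(O)cc1O | starting material
2 | isovaleryl chloride (3-methylbutanoyl chloride) | CC(C)CC(Cl)=O | starting material
3 | 1-(2,4-dihydroxy-5-methylphenyl)-3-methylbutan-1-one | Cc1cc(C(=O)CC(C)C)c(O)cc1O | intermediate
4 | formaldehyde | C=O | starting material
5 | 1-[2,4-dihydroxy-3-(hydroxymethyl)-5-methylphenyl]-3-methylbutan-1-one | Cc1cc(C(=O)CC(C)C)c(O)c(CO)c1O | intermediate
6 | bis[2,6-dihydroxy-3-methyl-5-(3-methylbutanoyl)phenyl]methane (C3'–CH2–C3' dimer of 3) | Cc1cc(C(=O)CC(C)C)c(O)c(Cc2c(O)c(C)cc(C(=O)CC(C)C)c2O)c1O | intermediate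
7 | O-methylhydroxylamine hydrochloride | CON.Cl | starting material
8 | (E,E)-bis(O-methyl oxime) of 6, four free phenols | Cc1cc(/C(CC(C)C)=N/OC)c(O)c(Cc2c(O)c(C)cc(/C(CC(C)C)=N/OC)c2O)c1O | intermediate
9 | (E,E)-bis(O-methyl oxime) tetrapivalate with C6'–H on both rings (key-step precursor) | Cc1cc(/C(CC(C)C)=N/OC)c(OC(=O)C(C)(C)C)c(Cc2c(OC(=O)C(C)(C)C)c(C)cc(/C(CC(C)C)=N/OC)c2OC(=O)C(C)(C)C)c1OC(=O)C(C)(C)C | intermediate
10 | (E,E)-bis(O-methyl oxime) tetrapivalate with C6'–OCH3 on one ring and C6'–H on the other | COc1c(C)c(OC(=O)C(C)(C)C)c(Cc2c(OC(=O)C(C)(C)C)c(C)cc(/C(CC(C)C)=N/OC)c2OC(=O)C(C)(C)C)c(OC(=O)C(C)(C)C)c1/C(CC(C)C)=N/OC | intermediate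
11 | (E,E)-bis(O-methyl oxime) tetrapivalate with C6'–OCH3 on both rings (key-step product) | COc1c(C)c(OC(=O)C(C)(C)C)c(Cc2c(OC(=O)C(C)(C)C)c(C)c(OC)c(/C(CC(C)C)=N/OC)c2OC(=O)C(C)(C)C)c(OC(=O)C(C)(C)C)c1/C(CC(C)C)=N/OC | intermediate
12 | bis(N–H ketimine) tetrapivalate, bis[3-(1-imino-3-methylbutyl)-4-methoxy-5-methyl-2,6-bis(pivaloyloxy)phenyl]methane | COc1c(C)c(OC(=O)C(C)(C)C)c(Cc2c(OC(=O)C(C)(C)C)c(C)c(OC)c(C(=N)CC(C)C)c2OC(=O)C(C)(C)C)c(OC(=O)C(C)(C)C)c1C(=N)CC(C)C | intermediate
13 | tetrapivalate of the target, bis[4-methoxy-3-methyl-5-(3-methylbutanoyl)-2,6-bis(pivaloyloxy)phenyl]methane | COc1c(C)c(OC(=O)C(C)(C)C)c(Cc2c(OC(=O)C(C)(C)C)c(C)c(OC)c(C(=O)CC(C)C)c2OC(=O)C(C)(C)C)c(OC(=O)C(C)(C)C)c1C(=O)CC(C)C | intermediate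
14 | 3',3'''-methylenebis(2',4'-dihydroxy-6'-methoxy-β,5'-dimethylbutyrophenone) | COc1c(C)c(O)c(Cc2c(O)c(C)c(OC)c(C(=O)CC(C)C)c2O)c(O)c1C(=O)CC(C)C | target

**Step count**

Total steps: 7. Longest linear sequence: 7 steps (1 to 14).

**Steps most likely to fail**

Step 5. The cyclopalladation may be slow at C6'–H, which is flanked by the C5' methyl group and by an oxime twisted by the C2' pivalate, so the reaction may stall after one methoxylation. Acetate may also transfer in place of methoxide at the tetravalent palladium stage, or a pivalate may be lost by methanolysis and the freed phenol oxidised. The fallback sets out from 9 and comes back at 11. 9 is oxygenated under the methanol-free parent conditions (Pd(OAc)2, PhI(OAc)2, AcOH/Ac2O, 100 °C) to the (E,E)-bis(C6'-acetoxy) bis(O-methyl oxime) tetrapivalate F1. The two acetates are then removed in the presence of the four hindered pivalates (catalytic K2CO3, MeOH/THF, 0 °C) to the C6',C6'-diphenol tetrapivalate F2. Williamson methylation of F2 (MeI, K2CO3, acetone, rt) should give 11.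

Step 6. The N–O reduction or the hydrolysis of the ketimine may be incomplete, because the imine carbon is shielded on both faces by the C2' and C6' substituents of a perpendicular ring; acyl transfer from the C2' pivalate to the ketimine nitrogen could further divert material. The fallback sets out from 11 and comes back at 14, with the endgame order reversed. NaOMe in MeOH/THF first removes the pivalates to give the tetraphenol (E,E)-bis(O-methyl oxime) F3. The methoxime groups of F3 are then exchanged onto a sacrificial carbonyl compound (glyoxylic acid, aq. HCl, dioxane, 80 °C), the free C2' hydroxyl now assisting protonation at nitrogen, which should give 14 directly.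

Step 4. Acylation of four di-ortho-substituted, hydrogen-bonded phenols by a bulky acyl chloride may stop at partly esterified material. The fallback sets out from 8 and comes back at 14, replacing the esters by ethers installed through a less demanding O-alkylation. BnBr, K2CO3 in DMF at 60 °C should give the (E,E)-bis(O-methyl oxime) tetrabenzyl ether F4. The conditions of step 5 (Pd(OAc)2, PhI(OAc)2, MeOH, 90 °C) should then give the C6',C6'-dimethoxy bis(O-methyl oxime) tetrabenzyl ether F5. TiCl3 in aqueous HCl/dioxane should give the bis-ketone tetrabenzyl ether F6. Hydrogenolysis of F6 (H2, Pd/C, EtOAc, rt) should give 14 without any basic step.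

**Further compounds**

F1 | step 5 | (E,E)-bis(C6'-acetoxy) bis(O-methyl oxime) tetrapivalate | CC(=O)Oc1c(C)c(OC(=O)C(C)(C)C)c(Cc2c(OC(=O)C(C)(C)C)c(C)c(OC(C)=O)c(/C(CC(C)C)=N/OC)c2OC(=O)C(C)(C)C)c(OC(=O)C(C)(C)C)c1/C(CC(C)C)=N/OC
F2 | step 5 | C6',C6'-diphenol (E,E)-bis(O-methyl oxime) tetrapivalate | Oc1c(C)c(OC(=O)C(C)(C)C)c(Cc2c(OC(=O)C(C)(C)C)c(C)c(O)c(/C(CC(C)C)=N/OC)c2OC(=O)C(C)(C)C)c(OC(=O)C(C)(C)C)c1/C(CC(C)C)=N/OC
F3 | step 6 | tetraphenol (E,E)-bis(O-methyl oxime) of the target | COc1c(C)c(O)c(Cc2c(O)c(C)c(OC)c(/C(CC(C)C)=N/OC)c2O)c(O)c1/C(CC(C)C)=N/OC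
F4 | step 4 | (E,E)-bis(O-methyl oxime) tetrabenzyl ether with C6'–H on both rings | Cc1cc(/C(CC(C)C)=N/OC)c(OCc3ccccc3)c(Cc2c(OCc3ccccc3)c(C)cc(/C(CC(C)C)=N/OC)c2OCc3ccccc3)c1OCc3ccccc3
F5 | step 4 | C6',C6'-dimethoxy (E,E)-bis(O-methyl oxime) tetrabenzyl ether | COc1c(C)c(OCc3ccccc3)c(Cc2c(OCc3ccccc3)c(C)c(OC)c(/C(CC(C)C)=N/OC)c2OCc3ccccc3)c(OCc3ccccc3)c1/C(CC(C)C)=N/OC
F6 | step 4 | tetrabenzyl ether of the target (bis-ketone) | COc1c(C)c(OCc3ccccc3)c(Cc2c(OCc3ccccc3)c(C)c(OC)c(C(=O)CC(C)C)c2OCc3ccccc3)c(OCc3ccccc3)c1C(=O)CC(C)C
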